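## Analysis of the target

The target is a single cyclohexene carbocycle with one exocyclic carbon. Numbering the ring C1 (OMe), C2=C3 (C3 carries C7H2OBz), C4 (OH), C5 (OBz), C6 (OH), every ring carbon except C2 bears an oxygen or carbon substituent. The four stereocentres C1, C6, C5 and C4 are contiguous and all R; on the ring O1 and O6 are cis, O6 and O5 trans, O5 and O4 cis. Five oxygens occur in three states (one methyl ether, two benzoates, two free hydroxyls), and O1, O4 and O7 are allylic. The sensitive points are the C5 benzoate, which lies between two free hydroxyls and can migrate under base, the allylic C–O bonds, which can ionise under acid, and the alkene, which rules out hydrogenolysis at the end. The skeleton is simple; the difficulty is to tell the oxygens apart (methylate O1 but not O6 or O4, acylate O5 but not its neighbours) while fixing four stereocentres in absolute terms. The strategy rests on reading C1 as a disguised anomeric carbon: it bears a methoxy group and sits next to the oxygen-free C2, so replacing the C1–C2 bond by a bond from C1 to an oxygen on C3 turns the ring into a methyl hexopyranoside. In that pyranoside C6, C5 and C4 are C2, C3 and C4 of D-altrose and the cis O1/O6 relation is that of the β anomer, so the methyl ether is the glycosidic methyl group and three stereocentres come with the sugar.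

## Retrosynthetic reasoning

**21 to 20.** The two free hydroxyls on C4 and C6 are unmasked last, because once they are free the C5 benzoate can migrate. They are carried as benzyl ethers, which survive Lewis acid, base and palladium. The forward step must remove them without hydrogen (alkene, allylic esters) and without base.

**20 to 19 and 9, then 19 to 17 and 18.** The O7–acyl bond is cut first, then the C3–C7 bond. C7 is the only carbon that a hexose-derived ring does not contain, so it is the natural piece to add late. Cutting at the sp2 carbon C3 leaves a vinyl electrophile 17 and the one-carbon stannane 18; the cross-coupling fixes the alkene at C2=C3.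

**17 to 15.** The enol triflate comes from ketone 15 by enolisation toward the C2 methylene. The forward step must choose C2 over C4 and must not expel the β-oxygen substituents.

**15 to 13 (key disconnection).** The C1–C2 bond is cut and C1 is reconnected to the oxygen on C3, which turns the cyclohexanone into the enol-ether pyranoside 13. This is the cut that makes the O1 problem disappear: the methoxy group is the aglycon of a methyl glycoside and never has to be introduced selectively. The forward reaction has to break the endocyclic C1–O bond under Lewis acid promotion, join C2 to C1, keep the carbonyl at C3 and keep the configuration at C1.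

**13 to 12 to 11.** The exocyclic enol ether is made by elimination of a primary iodide, and the iodide from the primary alcohol of 11. Only sugar C5 loses its configuration, and it is trigonal in the target anyway.

**11 to 10, then 10 to 8 and 9.** The O4 benzyl ether and the free O6–H are one benzylidene acetal in 10; regioselective reductive opening supplies the benzyl group from the acetal carbon. The benzoate is put on the only free hydroxyl of 8, which is the oxygen that becomes O5.

**8 to 6 and 7, then 6 to 4 to 3 to 1 and 2.** The C2–O bond of the sugar is cut back to the allo epoxide 6 and benzyl alcohol 7. Trans-diaxial opening inverts C2, leaves O3 free and thus distinguishes O2 from O3 in one operation. The epoxide itself comes from the gluco diol 3 through the disulfonate 4 with inversion at C3, and 3 from glucoside 1 and acetal 2.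

## Alternatives that were turned down

**Alternative 1:** The ring is cut at C1–C2 and C3–C4 into the C2-symmetric acetonide dialdehyde A1 (C1, C6, C5, C4) and the silylated propargyl ether A2 (C2, C3, C7). In the forward step the alkyne complex made from A2 with Ti(OiPr)4 and iPrMgCl (a source of divalent titanium) would add through both alkyne carbons to the two aldehydes of A1 and give the cyclohexenediol A3.
- For it: the ring, the alkene and C7 appear in one step from two small pieces, and the O1/O6 and O4/O5 cis relations have the same C2 symmetry as A1. On convergence and step count to the carbocycle it is clearly stronger than the chosen route.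
- Against it: the second carbonyl insertion has to take place at the silyl-bearing vinyl–titanium bond, the less reactive one. Two carbinol centres are set with open-chain induction from an α-alkoxy aldehyde. A3 then has two near-equivalent allylic hydroxyls, of which only O1 may be methylated, and an acetonide whose two oxygens must be told apart for the C5 benzoate. The vinyl silane also has to be removed.
- Comparison: the oxygen-differentiation problem, which is the real problem of the target, is left for the end and made harder by the pseudo-symmetry. The chosen route has every oxygen distinguished from the sugar stage.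

**Alternative 2:** The ring is cut at C3–C4 and C5–C6 into 2-pyrone A4 and vinylene carbonate A5. An endo Diels–Alder reaction under high pressure with a chiral Lewis acid would give the bridged lactone carbonate A6, whose lactone carbonyl is C7.
- For it: all seven carbons and four stereocentres come from two flat commodity chemicals in one step, and the endo rule gives O5 trans to O6 and cis to O4 as required. On ring-forming economy it is the strongest of all.
- Against it: neither partner is activated, and neither offers two-point binding to a chiral Lewis acid, so the absolute configuration has no firm basis. Bridged pyrone adducts lose CO2 on heating. The alkene sits at C1=C2 and must be moved to C2=C3 while an oxygen is brought to C1 cis to O6 and methylated selectively. The two carbonate oxygens are equivalent in kind and must be differentiated.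
- Comparison: a long, poorly controlled sequence would follow the cycloaddition. The chosen route takes the absolute configuration from a sugar and obtains the methyl ether without a selective methylation.

**Alternative 3:** The ring is cut at C1–C6 to the open-chain aldehyde A7, which carries an allylic dimethyl acetal. CrCl2 with Me3SiI would convert the acetal into a γ-methoxyallyl species of trivalent chromium that adds through C1 to the C6 aldehyde and gives the cyclohexenol A8.
- For it: the methyl ether, the C2=C3 alkene, C7 and the C6 hydroxyl all emerge in the ring-forming step. On this point it is stronger than the chosen route, which needs three further steps for C7 and the alkene.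
- Against it: A7 needs its own multistep synthesis with two stereocentres, a trisubstituted alkene and an epimerisable α-benzoyloxy aldehyde. In one of its forms the allylchromium unit has the metal on C3 next to the silyloxy-bearing C4, which invites β-elimination. The anti preference of the open-chain reaction comes from a chair transition state that is not available when the allyl unit is part of the forming ring, so the cis O1/O6 outcome cannot be argued. The end game must exchange a silyl group on O7 for a benzoate beside a free O6–H.
- Comparison: the chosen route sets only one stereocentre in its key step, on a substrate class where the reaction type is established, and reaches its precursor by textbook carbohydrate steps.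

Key step: step 9

Remark on the chemistry: the rearrangement of step 9 is assumed to keep the anomeric configuration with the β-glycoside 13 as it does in the established cases; carbocycle atoms are numbered C1 (OMe), C2, C3 (bears C7), C4, C5, C6 throughout, and sugar locants are marked as such.

## Route

Step 1
Reactants: 1 methyl β-D-glucopyranoside; 2 benzaldehyde dimethyl acetal
Product: 3 methyl 4,6-O-[(R)-benzylidene]-β-D-glucopyranoside
Conditions: PhCH(OMe)2, camphorsulfonic acid (cat.), MeCN, 60 °C
Reagents that add atoms: benzaldehyde dimethyl acetal (2), COC(OC)c1ccccc1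
Why: Acid-catalysed transacetalisation under thermodynamic control selects the six-membered 4,6-acetal (trans-fused 1,3-dioxane) over an acetal on the trans-2,3-diol; the acetal carbon takes the R configuration with phenyl equatorial.

Step 2
Reactants: 3 methyl 4,6-O-[(R)-benzylidene]-β-D-glucopyranoside
Product: 4 methyl 4,6-O-[(R)-benzylidene]-2,3-di-O-(4-methylbenzenesulfonyl)-β-D-glucopyranoside
Conditions: TsCl (3 equiv), pyridine, DMAP (cat.), 40 °C
Reagents that add atoms: p-toluenesulfonyl chloride, Cc1ccc(cc1)S(=O)(=O)Cl
Why: Plain O-sulfonylation of both secondary hydroxyls with pyridine as base and DMAP as transfer catalyst; no stereocentre is touched.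

Step 3
Reactants: 4 methyl 4,6-O-[(R)-benzylidene]-2,3-di-O-(4-methylbenzenesulfonyl)-β-D-glucopyranoside
Product: 6 methyl 2,3-anhydro-4,6-O-[(R)-benzylidene]-β-D-allopyranoside, via sodium 2-alkoxide 3-tosylate 5 (not isolated)
Conditions: NaOMe, MeOH–CH2Cl2, rt to 40 °C
Reagents that add atoms: none
Why: Methoxide attacks sulfur of the C2 sulfonate, whose alkoxide is the better leaving group because O2 lies next to the acetal carbon C1, and the freed C2 alkoxide 5 displaces the C3 tosylate from the rear (intramolecular Williamson-type SN2 closure); sugar C3 is inverted and C2 retained, which defines the allo epoxide with its oxygen on the α face.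

Step 4
Reactants: 6 methyl 2,3-anhydro-4,6-O-[(R)-benzylidene]-β-D-allopyranoside; 7 benzyl alcohol
Product: 8 methyl 2-O-benzyl-4,6-O-[(R)-benzylidene]-β-D-altropyranoside
Conditions: NaH (1.5 equiv), BnOH, 110 °C; aqueous work-up
Reagents that add atoms: benzyl alcohol (7), OCc1ccccc1
Why: Trans-diaxial epoxide opening (Fürst–Plattner rule): in the benzylidene-locked half-chair the benzyl alkoxide attacks C2 from the β face through a chair-like transition state, inverting C2 and leaving the C3 oxygen α and free; this sets the altro configuration and distinguishes O2 (benzylated) from O3 (free).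

Step 5
Reactants: 8 methyl 2-O-benzyl-4,6-O-[(R)-benzylidene]-β-D-altropyranoside; 9 benzoyl chloride
Product: 10 methyl 3-O-benzoyl-2-O-benzyl-4,6-O-[(R)-benzylidene]-β-D-altropyranoside
Conditions: BzCl, pyridine, DMAP (cat.), CH2Cl2, 0 °C to 40 °C
Reagents that add atoms: benzoyl chloride (9), O=C(Cl)c1ccccc1
Why: DMAP-catalysed acylation of the single free (axial) hydroxyl; the benzoate is now on the oxygen that becomes O5 of the target.

Step 6
Reactants: 10 methyl 3-O-benzoyl-2-O-benzyl-4,6-O-[(R)-benzylidene]-β-D-altropyranoside
Product: 11 methyl 3-O-benzoyl-2,4-di-O-benzyl-β-D-altropyranoside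
Conditions: BH3·THF, Me3SiOTf (cat.), CH2Cl2, 0 °C; MeOH quench
Reagents that add atoms: none
Why: Lewis-acid-assisted reductive opening of the benzylidene acetal: the silyl triflate activates the less hindered O6, the acetal opens to an O4-benzylic oxocarbenium ion that borane reduces, so the benzyl group stays on O4 and the primary hydroxyl is freed; the benzoate is not reduced by borane at 0 °C.

Step 7
Reactants: 11 methyl 3-O-benzoyl-2,4-di-O-benzyl-β-D-altropyranoside
Product: 12 methyl 3-O-benzoyl-2,4-di-O-benzyl-6-deoxy-6-iodo-β-D-altropyranoside
Conditions: I2, PPh3, imidazole, toluene, 70 °C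
Reagents that add atoms: iodine, II
Why: Appel-type iodination of the primary alcohol through the alkoxyphosphonium iodide (SN2 at C6); the secondary centres, benzyl ethers and benzoate are inert.

Step 8
Reactants: 12 methyl 3-O-benzoyl-2,4-di-O-benzyl-6-deoxy-6-iodo-β-D-altropyranoside
Product: 13 methyl 3-O-benzoyl-2,4-di-O-benzyl-6-deoxy-β-D-arabino-hex-5-enopyranoside
Conditions: AgF, pyridine, rt, dark
Reagents that add atoms: none
Why: Silver-assisted E2 dehydroiodination across sugar C5–C6 gives the exocyclic enol ether; the conditions are mild enough for the benzoate, and the only stereocentre affected is C5, which becomes trigonal.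

Step 9
Reactants: 13 methyl 3-O-benzoyl-2,4-di-O-benzyl-6-deoxy-β-D-arabino-hex-5-enopyranoside
Product: 15 (2S,3S,4R,5R)-3-(benzoyloxy)-2,4-bis(benzyloxy)-5-methoxycyclohexan-1-one, via ring-opened titanium enolate oxocarbenium zwitterion 14 (not isolated)
Conditions: Ti(OiPr)Cl3 (1.5–2 equiv), CH2Cl2, −78 °C, short reaction time; aq. NaHCO3
Reagents that add atoms: none
Why: Ti(OiPr)Cl3 binds the ring oxygen of 13 and, with a lone pair of the methoxy oxygen antiperiplanar to the C1–O5 bond, the endocyclic bond ionises to zwitterion 14, a methoxy-stabilised oxocarbenium ion tethered to a titanium enolate; the enolate is a far better leaving group than titanium-bound methoxide, which steers the cleavage to the endocyclic bond. The enolate carbon (sugar C6, carbocycle C2) then adds to the oxocarbenium carbon C1 in an intramolecular Mukaiyama-type aldol step that forms C1–C2 and releases ketone 15. The closest known reaction type is the Lewis-acid-promoted rearrangement of 6-deoxyhex-5-enopyranosides to carbocycles with retention of the aglycon, a relative of the Ferrier carbocyclisation; a chlorotitanium reagent without transferable hydride leaves the C3 carbonyl in place. The ring closes in the 6-(enolendo)-exo-trig mode, with the enolate C=C inside and the C=O+ bond outside the new ring. C1 is the only stereocentre made: because C2 and the departing oxygen sit on the same trigonal carbon, least-motion recombination inside the contact ion pair through a chair-like array should put C2 on the face of C1 that the oxygen has just left, so the β configuration is retained and OMe ends up cis to the C6 benzyloxy group and trans to the C5 benzoate. The step needs endocyclic over exocyclic C–O cleavage, recombination faster than rotation about the former C1–C2 bond of the sugar, and survival of the ester; the small electron-releasing methyl aglycon, the low temperature with a short reaction time, and the non-reducing, weakly nucleophilic titanium reagent are what secure these. C4, C5 and C6 are not touched and keep the configuration set in the sugar.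

Step 10
Reactants: 15 (2S,3S,4R,5R)-3-(benzoyloxy)-2,4-bis(benzyloxy)-5-methoxycyclohexan-1-one
Product: 17 enol triflate of 15 toward C2 (C3–OTf, C2=C3; C1 R, O6 cis and O5, O4 trans to O1), via lithium enolate 16 (not isolated)
Conditions: LiN(SiMe3)2, THF, −78 °C; 2-[N,N-bis(trifluoromethylsulfonyl)amino]-5-chloropyridine, −78 °C
Reagents that add atoms: 2-[N,N-bis(trifluoromethylsulfonyl)amino]-5-chloropyridine, FC(F)(F)S(=O)(=O)N(c1ccc(Cl)cn1)S(=O)(=O)C(F)(F)F
Why: Kinetic deprotonation by the hindered amide base at the unhindered C2 methylene, not at the tertiary alkoxy-flanked C4–H, gives lithium enolate 16, which the electrophilic N-pyridyl triflimide sulfonylates on oxygen at −78 °C; the lithium counter-ion, the low temperature and the immediate trap are chosen to outrun E1cB loss of the C1 methoxide, and no stereocentre is formed.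

Step 11
Reactants: 17 enol triflate; 18 (tributylstannyl)methanol
Product: 19 allylic alcohol (C3–CH2OH, C2=C3; ring configuration as in 17)
Conditions: Bu3SnCH2OH, Pd(PPh3)4 (cat.), LiCl, 1,4-dioxane, 90 °C
Reagents that add atoms: (tributylstannyl)methanol (18), OC[Sn](CCCC)(CCCC)CCCC
Why: Stille cross-coupling: zerovalent palladium inserts into the C3–OTf bond, LiCl turns the divalent palladium triflate into the chloride that undergoes transmetalation with the hydroxymethyl stannane, and reductive elimination forms C3–C7 with the alkene fixed at C2=C3; the free hydroxyl of 18 is tolerated and no stereocentre is involved.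

Step 12
Reactants: 19 allylic alcohol; 9 benzoyl chloride
Product: 20 4,6-di-O-benzyl ether of the target (C7–OBz, C5–OBz, C4–OBn, C6–OBn, C1–OMe)
Conditions: BzCl, pyridine, DMAP (cat.), CH2Cl2, 0 °C
Reagents that add atoms: benzoyl chloride (9), O=C(Cl)c1ccccc1
Why: Esterification of the only free hydroxyl (primary, allylic); at this stage there is no free neighbouring hydroxyl to which a benzoate could migrate.

Step 13
Reactants: 20 4,6-di-O-benzyl ether of the target
Product: 21 [(3R,4R,5R,6R)-5-(benzoyloxy)-4,6-dihydroxy-3-methoxycyclohex-1-en-1-yl]methyl benzoate (target)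
Conditions: BCl3, pentamethylbenzene, CH2Cl2, −78 °C; MeOH quench at −78 °C
Reagents that add atoms: none
Why: Lewis-acid dealkylation of the two benzyl ethers: BCl3 coordinates the ether oxygens, the C–O bonds break on the benzylic side and pentamethylbenzene traps the benzyl cations by Friedel–Crafts alkylation; at −78 °C the methyl ether, both benzoates and the alkene should be untouched, and the acidic methanol quench gives no opening for base-induced benzoate migration.

## Compound list

1 | methyl β-D-glucopyranoside | CO[C@@H]1O[C@H](CO)[C@@H](O)[C@H](O)[C@H]1O | starting material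
2 | benzaldehyde dimethyl acetal | COC(OC)c1ccccc1 | starting material
3 | methyl 4,6-O-[(R)-benzylidene]-β-D-glucopyranoside | CO[C@@H]1O[C@@H]2CO[C@@H](c3ccccc3)O[C@H]2[C@H](O)[C@H]1O | intermediate
4 | methyl 4,6-O-[(R)-benzylidene]-2,3-di-O-(4-methylbenzenesulfonyl)-β-D-glucopyranoside | CO[C@@H]1O[C@@H]2CO[C@@H](c3ccccc3)O[C@H]2[C@H](OS(=O)(=O)c3ccc(C)cc3)[C@H]1OS(=O)(=O)c1ccc(C)cc1 | intermediate
5 | sodium 2-alkoxide of methyl 4,6-O-[(R)-benzylidene]-3-O-(4-methylbenzenesulfonyl)-β-D-glucopyranoside | CO[C@@H]1O[C@@H]2CO[C@@H](c3ccccc3)O[C@H]2[C@H](OS(=O)(=O)c3ccc(C)cc3)[C@H]1[O-].[Na+] | intermediate (not isolated)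
6 | methyl 2,3-anhydro-4,6-O-[(R)-benzylidene]-β-D-allopyranoside | CO[C@@H]1O[C@@H]2CO[C@@H](c3ccccc3)O[C@H]2[C@@H]4[C@H]1O4 | intermediate
7 | benzyl alcohol | OCc1ccccc1 | starting material
8 | methyl 2-O-benzyl-4,6-O-[(R)-benzylidene]-β-D-altropyranoside | CO[C@@H]1O[C@@H]2CO[C@@H](c3ccccc3)O[C@H]2[C@@H](O)[C@@H]1OCc1ccccc1 | intermediate
9 | benzoyl chloride | O=C(Cl)c1ccccc1 | starting material
10 | methyl 3-O-benzoyl-2-O-benzyl-4,6-O-[(R)-benzylidene]-β-D-altropyranoside | CO[C@@H]1O[C@@H]2CO[C@@H](c3ccccc3)O[C@H]2[C@@H](OC(=O)c3ccccc3)[C@@H]1OCc1ccccc1 | intermediate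
11 | methyl 3-O-benzoyl-2,4-di-O-benzyl-β-D-altropyranoside | CO[C@@H]1O[C@H](CO)[C@@H](OCc2ccccc2)[C@@H](OC(=O)c2ccccc2)[C@@H]1OCc1ccccc1 | intermediate
12 | methyl 3-O-benzoyl-2,4-di-O-benzyl-6-deoxy-6-iodo-β-D-altropyranoside | CO[C@@H]1O[C@H](CI)[C@@H](OCc2ccccc2)[C@@H](OC(=O)c2ccccc2)[C@@H]1OCc1ccccc1 | intermediate
13 | methyl 3-O-benzoyl-2,4-di-O-benzyl-6-deoxy-β-D-arabino-hex-5-enopyranoside | CO[C@@H]1OC(=C)[C@@H](OCc2ccccc2)[C@@H](OC(=O)c2ccccc2)[C@@H]1OCc1ccccc1 | intermediate
14 | ring-opened zwitterion: methoxy oxocarbenium ion at C1 tethered to the trichloro(isopropoxy)titanate enolate of sugar C5 | CC(C)O[Ti-](Cl)(Cl)(Cl)OC(=C)[C@@H](OCc1ccccc1)[C@@H](OC(=O)c1ccccc1)[C@H](OCc1ccccc1)C=[O+]C | intermediate (not isolated)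
15 | (2S,3S,4R,5R)-3-(benzoyloxy)-2,4-bis(benzyloxy)-5-methoxycyclohexan-1-one | CO[C@@H]1CC(=O)[C@@H](OCc2ccccc2)[C@@H](OC(=O)c2ccccc2)[C@@H]1OCc1ccccc1 | intermediate
16 | lithium C2=C3 enolate of 15 | [Li+].CO[C@@H]1C=C([O-])[C@@H](OCc2ccccc2)[C@@H](OC(=O)c2ccccc2)[C@@H]1OCc1ccccc1 | intermediate (not isolated)
17 | enol triflate: 5-(benzoyloxy)-4,6-bis(benzyloxy)-3-methoxycyclohex-1-en-1-yl trifluoromethanesulfonate, configured as 15 | CO[C@@H]1C=C(OS(=O)(=O)C(F)(F)F)[C@@H](OCc2ccccc2)[C@@H](OC(=O)c2ccccc2)[C@@H]1OCc1ccccc1 | intermediate
18 | (tributylstannyl)methanol | OC[Sn](CCCC)(CCCC)CCCC | starting material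
19 | allylic alcohol: 2,6-bis(benzyloxy)-3-(hydroxymethyl)-5-methoxycyclohex-3-en-1-yl benzoate, configured as 15 | CO[C@@H]1C=C(CO)[C@@H](OCc2ccccc2)[C@@H](OC(=O)c2ccccc2)[C@@H]1OCc1ccccc1 | intermediate
20 | [5-(benzoyloxy)-4,6-bis(benzyloxy)-3-methoxycyclohex-1-en-1-yl]methyl benzoate, configured as 21 | CO[C@@H]1C=C(COC(=O)c2ccccc2)[C@@H](OCc2ccccc2)[C@@H](OC(=O)c2ccccc2)[C@@H]1OCc1ccccc1 | intermediate
21 | [(3R,4R,5R,6R)-5-(benzoyloxy)-4,6-dihydroxy-3-methoxycyclohex-1-en-1-yl]methyl benzoate | CO[C@@H]1C=C(COC(=O)c2ccccc2)[C@@H](O)[C@@H](OC(=O)c2ccccc2)[C@@H]1O | target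

## Step count and risks

Total step count: 13.
Longest linear sequence: 13 steps (1 to 21).

**Step 9 (key step).** The ion pair may lose its stereochemical memory: rotation of the oxocarbenium ion before recombination would scramble C1, and the 1,2-cis β-altro pattern is not the best-tested case of this rearrangement. Exocyclic cleavage with loss of the methoxy group, or interception of the cation by the neighbouring benzoate carbonyl, could also compete. Fallback from 13 back to 15: Ferrier carbocyclisation with catalytic Hg(OCOCF3)2 (divalent mercury) in aqueous acetone gives, with loss of the aglycon, the hydroxy ketone F1. By the usual trend of that reaction the new hydroxyl lies trans to the substituent on sugar C3, which is the configuration needed. Non-basic O-methylation with MeOTf and 2,6-di-tert-butyl-4-methylpyridine then gives 15.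

**Step 10.** The enolate may form toward C4, or may expel the C1 methoxide or the C5 benzoate (E1cB) before it is triflated, since both α positions have a β leaving group. Fallback from 15 to 20 without any enolate:
- Zn/CH2Br2/TiCl4 methylenation gives the exocyclic methylene compound F2.
- OsO4 (cat.) with N-methylmorpholine N-oxide gives the C3,C7-diol F3; either C3 epimer serves, because C3 becomes trigonal again.
- Benzoyl chloride 9 in pyridine at −20 °C acylates only the primary hydroxyl and gives the tertiary alcohol F4.
- SOCl2/pyridine dehydration should remove an axial C2 hydrogen rather than the C4 hydrogen, which sits on an oxygen-bearing carbon and would lead to an enol ether, and gives 20.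

Steps 11 and 12 are then not needed.

**Step 11.** Transfer of the sp3 hydroxymethyl group from tin is slow, so reduction of the triflate or butyl transfer may win. Fallback from 17 to 20:
- Methoxycarbonylation (CO, MeOH, Et3N, Pd(OAc)2, 1,1'-bis(diphenylphosphino)ferrocene, DMF) gives the methyl enoate F5.
- iBu2AlH reduces the enoate to the allylic alcohol and cleaves the C5 benzoate at the same time, giving the diol F6.
- Benzoyl chloride 9 with pyridine and DMAP acylates O5 and O7 together, which is exactly the pattern of 20.

**Step 13.** The boron Lewis acid may ionise the allylic C1–OMe or C4–O bonds or cleave the methyl ether, and the C5 benzoate may migrate during work-up. Fallback from 15 to 21 with a change of protecting groups before the alkene exists: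
- Hydrogenolysis (H2, Pd(OH)2/C, EtOAc) gives the dihydroxy ketone F7.
- Et3SiOTf/2,6-lutidine at −78 °C gives the bis(triethylsilyl) ether F8.
- The conditions of steps 10 to 12 give in turn the enol triflate F9, the allylic alcohol F10 and the dibenzoate F11.
- HF·pyridine in THF removes both silyl groups under acidic, non-reductive conditions and gives 21.

## Further compounds

F1 | step 9 | (2S,3S,4R,5R)-3-(benzoyloxy)-2,4-bis(benzyloxy)-5-hydroxycyclohexan-1-one | O[C@@H]1CC(=O)[C@@H](OCc2ccccc2)[C@@H](OC(=O)c2ccccc2)[C@@H]1OCc1ccccc1
F2 | step 10 | 2,6-bis(benzyloxy)-5-methoxy-3-methylidenecyclohexyl benzoate, configured as 15 | CO[C@@H]1CC(=C)[C@@H](OCc2ccccc2)[C@@H](OC(=O)c2ccccc2)[C@@H]1OCc1ccccc1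
F3 | step 10 | 2,6-bis(benzyloxy)-3-hydroxy-3-(hydroxymethyl)-5-methoxycyclohexyl benzoate, C3 epimers, otherwise configured as 15 | CO[C@@H]1CC(O)(CO)[C@@H](OCc2ccccc2)[C@@H](OC(=O)c2ccccc2)[C@@H]1OCc1ccccc1
F4 | step 10 | [3-(benzoyloxy)-2,4-bis(benzyloxy)-1-hydroxy-5-methoxycyclohexyl]methyl benzoate, C1 epimers of the cyclohexanol, otherwise configured as 15 | CO[C@@H]1CC(O)(COC(=O)c2ccccc2)[C@@H](OCc2ccccc2)[C@@H](OC(=O)c2ccccc2)[C@@H]1OCc1ccccc1
F5 | step 11 | methyl 5-(benzoyloxy)-4,6-bis(benzyloxy)-3-methoxycyclohex-1-ene-1-carboxylate, configured as 17 | CO[C@@H]1C=C(C(=O)OC)[C@@H](OCc2ccccc2)[C@@H](OC(=O)c2ccccc2)[C@@H]1OCc1ccccc1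
F6 | step 11 | 2,6-bis(benzyloxy)-3-(hydroxymethyl)-5-methoxycyclohex-3-en-1-ol, configured as 19 | CO[C@@H]1C=C(CO)[C@@H](OCc2ccccc2)[C@@H](O)[C@@H]1OCc1ccccc1
F7 | step 13 | 2,6-dihydroxy-3-methoxy-5-oxocyclohexyl benzoate, configured as 15 | CO[C@@H]1CC(=O)[C@@H](O)[C@@H](OC(=O)c2ccccc2)[C@@H]1O
F8 | step 13 | 3-methoxy-5-oxo-2,6-bis(triethylsilyloxy)cyclohexyl benzoate, configured as 15 | CO[C@@H]1CC(=O)[C@@H](O[Si](CC)(CC)CC)[C@@H](OC(=O)c2ccccc2)[C@@H]1O[Si](CC)(CC)CC
F9 | step 13 | 5-(benzoyloxy)-3-methoxy-4,6-bis(triethylsilyloxy)cyclohex-1-en-1-yl trifluoromethanesulfonate, configured as 17 | CO[C@@H]1C=C(OS(=O)(=O)C(F)(F)F)[C@@H](O[Si](CC)(CC)CC)[C@@H](OC(=O)c2ccccc2)[C@@H]1O[Si](CC)(CC)CC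
F10 | step 13 | 3-(hydroxymethyl)-5-methoxy-2,6-bis(triethylsilyloxy)cyclohex-3-en-1-yl benzoate, configured as 19 | CO[C@@H]1C=C(CO)[C@@H](O[Si](CC)(CC)CC)[C@@H](OC(=O)c2ccccc2)[C@@H]1O[Si](CC)(CC)CC
F11 | step 13 | [5-(benzoyloxy)-3-methoxy-4,6-bis(triethylsilyloxy)cyclohex-1-en-1-yl]methyl benzoate, configured as 21 | CO[C@@H]1C=C(COC(=O)c2ccccc2)[C@@H](O[Si](CC)(CC)CC)[C@@H](OC(=O)c2ccccc2)[C@@H]1O[Si](CC)(CC)CC
A1 | alternative 1 | (4S,5S)-2,2-dimethyl-1,3-dioxolane-4,5-dicarbaldehyde | O=C[C@H]1OC(C)(C)O[C@@H]1C=O
A2 | alternative 1 | tert-butyldimethyl{[3-(trimethylsilyl)prop-2-yn-1-yl]oxy}silane | C[Si](C)(C)C#CCO[Si](C)(C)C(C)(C)C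
A3 | alternative 1 | cyclohex-2-ene-1,4-diol with a trans 5,6-O-isopropylidene acetal, trimethylsilyl on C2 and CH2OSi(tBu)Me2 on C3 | O[C@@H]1C(=C(CO[Si](C)(C)C(C)(C)C)[C@@H](O)[C@H]2OC(C)(C)O[C@H]12)[Si](C)(C)C
A4 | alternative 2 | 2H-pyran-2-one | O=c1cccco1
A5 | alternative 2 | vinylene carbonate (1,3-dioxol-2-one) | O=c1occo1
A6 | alternative 2 | endo 2-oxabicyclo[2.2.2]oct-5-en-3-one with a cis-fused cyclic carbonate on C7 and C8 | O=C1O[C@@H]2C=C[C@H]1[C@H]3OC(=O)O[C@@H]23
A7 | alternative 3 | (Z)-configured open-chain aldehyde: 2-(benzoyloxy)-3-(tert-butyldimethylsilyloxy)-4-[(tert-butyldiphenylsilyloxy)methyl]-6,6-dimethoxyhex-4-enal | COC(OC)/C=C(/CO[Si](c1ccccc1)(c1ccccc1)C(C)(C)C)[C@@H](O[Si](C)(C)C(C)(C)C)[C@@H](OC(=O)c1ccccc1)C=O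
A8 | alternative 3 | cyclohexenol with C1 methyl ether, free C6 hydroxyl, C5 benzoate, C4 tert-butyldimethylsilyl ether and C7 tert-butyldiphenylsilyl ether, configured as the target | CO[C@@H]1C=C(CO[Si](c2ccccc2)(c2ccccc2)C(C)(C)C)[C@@H](O[Si](C)(C)C(C)(C)C)[C@@H](OC(=O)c2ccccc2)[C@@H]1O
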